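**Retrosynthetic overview**

1. The last bonds made are the C11–O aryl ether (Mitsunobu reaction with purchased isofraxidin) and, before it, the C3 isovalerate; both sit on a 3α,11-dioxygenated drim-7-en-6-one core.
2. C5 (α to the C6 ketone) and C9 (γ to it through C7=C8) are epimerisable, so the core is traced back to its cis-fused 8(9)-en-6-one, and that to a δ-sultone in which one SO2 group ties O3 to C6 (oxidative desulfonylation returns C6=O and C3–OH together).
3. Key disconnection: C6–C7 and C5–C10, by an intramolecular Diels–Alder reaction of the tetrasubstituted diene C7=C8–C9=C10 with the sultone alkene C5=C6. Rings A and B form together, and C3, the only stereocenter made by catalysis, dictates C10, C5 and C6.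
4. Enabling feature: the axial C3 oxygen and the C6 carbonyl carbon are 1,4-related (O–C3–C4–C5–C6) and lie on the same face of ring A when C5 is cis-fused. One SO2 unit can therefore bridge them in a six-membered ring that activates C5=C6 and leaves the C1–C2 tether a single way to deliver the diene; the C6 ketone then lets C5 and C9 be corrected by equilibration.
5. Ring order: temporary sultone ring (metathesis), then rings A and B at once, then excision of the sultone; the coumarin is attached last. The acyclic precursor comes from but-2-yn-1-ol by anti-carbomagnesiation/allylation and an iridium-catalysed reverse prenylation.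

Key step: step 7

Remark on numbering: drimane numbering is used (C10 = methyl-bearing ring-fusion carbon, C5 = ring-fusion CH, C6 = ketone carbon, C7=C8 = enone alkene, C9 bears C11H2O, C3 = ester carbon, C4 = gem-dimethyl carbon); α is the face opposite to the C10 methyl.

Assumption: the (R)-SEGPHOS antipode of the iridium catalyst in step 4 is taken to give the (4R) carbinol 10; if the sense of induction is the opposite, the (S)-ligand is used and nothing else changes.

**Route**

Step 1
Reactants: 1 but-2-yn-1-ol; 2 prop-1-en-2-ylmagnesium bromide; 3 allyl bromide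
Product: 5 (2Z)-3-methyl-2-(prop-1-en-2-yl)hexa-2,5-dien-1-ol, via oxamagnesole chelate 4 (not isolated)
Conditions: 2 (3 equiv), CuI (10 mol %), THF, 0 °C → reflux; then 3, 0 → 23 °C; aq NH4Cl
Reagents that add atoms: none
Why: Hydroxyl-directed anti-carbomagnesiation of the propargylic alkoxide puts the isopropenyl group on the carbinol-side alkyne carbon and magnesium on the distal carbon, cis to CH2O in a five-membered chelate, and Cu-catalysed allylation of that alkenylmagnesium with retention should fix the tetrasubstituted alkene geometry (allyl cis to CH2OH).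

Step 2
Reactants: 5 (2Z)-3-methyl-2-(prop-1-en-2-yl)hexa-2,5-dien-1-ol
Product: 6 tert-butyl(dimethyl){[(2Z)-3-methyl-2-(prop-1-en-2-yl)hexa-2,5-dien-1-yl]oxy}silane
Conditions: TBSCl, imidazole, DMF, 23 °C
Reagents that add atoms: tert-butyldimethylsilyl chloride, CC(C)(C)[Si](C)(C)Cl
Why: Standard silylation of a primary allylic alcohol; the silyl ether masks C11–OH until the coumarin is attached.

Step 3
Reactants: 6 tert-butyl(dimethyl){[(2Z)-3-methyl-2-(prop-1-en-2-yl)hexa-2,5-dien-1-yl]oxy}silane
Product: 8 (4Z)-5-{[tert-butyl(dimethyl)silyl]oxymethyl}-4,6-dimethylhepta-4,6-dien-1-ol, via alkyl(disiamyl)borane 7 (not isolated)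
Conditions: Sia2BH (from BH3·THF and 2-methylbut-2-ene), THF, 0 °C; then NaOH, H2O2, 0 → 23 °C
Reagents that add atoms: hydrogen peroxide, OO
Why: Hydroboration–oxidation with the bulky disiamylborane should select the monosubstituted terminal alkene over the 1,1-disubstituted diene terminus and the tetrasubstituted alkene, giving the anti-Markovnikov primary alcohol.

Step 4
Reactants: 8 (4Z)-5-{[tert-butyl(dimethyl)silyl]oxymethyl}-4,6-dimethylhepta-4,6-dien-1-ol; 9 3-methylbuta-1,2-diene
Product: 10 (4R,7Z)-8-{[tert-butyl(dimethyl)silyl]oxymethyl}-3,3,7,9-tetramethyldeca-1,7,9-trien-4-ol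
Conditions: Ir(C3H5)[(R)-SEGPHOS](4-Cl-3-NO2-C6H2CO2) (5 mol %), 9 (3 equiv), PhMe, 60 °C, sealed tube
Reagents that add atoms: none
Why: Iridium-catalysed transfer-hydrogenative carbonyl reverse prenylation from the alcohol oxidation level: the alcohol is dehydrogenated to the aldehyde, the allene is hydrometallated to a prenyliridium species, and γ-addition through a closed chair transition state in the chiral ligand pocket should set the C3 carbinol (R) while installing C4 with its two methyls and the vinyl group.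

Step 5
Reactants: 10 (4R,7Z)-8-{[tert-butyl(dimethyl)silyl]oxymethyl}-3,3,7,9-tetramethyldeca-1,7,9-trien-4-ol; 11 2-chloroethanesulfonyl chloride
Product: 12 (4R,7Z)-8-{[tert-butyl(dimethyl)silyl]oxymethyl}-3,3,7,9-tetramethyldeca-1,7,9-trien-4-yl ethenesulfonate
Conditions: 11, Et3N (3 equiv), CH2Cl2, −20 → 0 °C
Reagents that add atoms: none
Why: O-Sulfonylation by ethenesulfonyl chloride generated in the flask by dehydrochlorination; this sulfene-type reagent should esterify even the hindered neopentyl carbinol without touching its configuration.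

Step 6
Reactants: 12 (4R,7Z)-8-{[tert-butyl(dimethyl)silyl]oxymethyl}-3,3,7,9-tetramethyldeca-1,7,9-trien-4-yl ethenesulfonate
Product: 13 (6R)-6-[(3Z)-4-{[tert-butyl(dimethyl)silyl]oxymethyl}-3,5-dimethylhexa-3,5-dien-1-yl]-5,5-dimethyl-5,6-dihydro-1,2-oxathiine 2,2-dioxide
Conditions: second-generation Grubbs catalyst RuCl2(H2IMes)(PCy3)(=CHPh) (5 mol %), CH2Cl2 (0.005 M), 40 °C
Reagents that add atoms: none
Why: Ring-closing metathesis of a homoallylic vinylsulfonate to an α,β-unsaturated δ-sultone, a six-membered closure helped by the gem-dimethyl group, while the hindered conjugated diene (one 1,1-disubstituted and one tetrasubstituted alkene) should be a poor metathesis partner.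

Step 7
Reactants: 13 (6R)-6-[(3Z)-4-{[tert-butyl(dimethyl)silyl]oxymethyl}-3,5-dimethylhexa-3,5-dien-1-yl]-5,5-dimethyl-5,6-dihydro-1,2-oxathiine 2,2-dioxide
Product: 14 (3R,5S,6S,10S)-11-[tert-butyl(dimethyl)silyl]oxy-5β-drim-8-ene bridged by SO2 between the 3α-oxygen and C6 (tricyclic δ-sultone; cis-fused decalin, C8=C9 alkene, C7H2)
Conditions: BHT (0.1 equiv), PhMe (0.01 M), sealed tube, 140 °C (13 kbar, CH2Cl2, 40 °C as the low-temperature variant)
Reagents that add atoms: none
Why: Concerted, asynchronous normal-electron-demand [4+2] cycloaddition in which the diene C7=C8–C9=C10 adds across the sultone alkene C5=C6, C7 bonding to the sulfur-bearing C6 and the fully substituted C10 to C5; the closest known reaction type is the intramolecular Diels–Alder reaction of vinylsulfonates that gives δ-sultones. Ring B closes as the six-membered cycloaddition ring, and ring A closes through the new C5–C10 bond, the C1–C2 chain from the sultone carbinol carbon C3 forming a six-membered chair (a type 1 closure onto a cyclic dienophile that gives a bicyclo[3.3.1] array of ring A and the sultone). The diene can reach only the face of C5=C6 that carries the C3–C2 bond, so C3 fixes C5 and C6; because the O–SO2 bridge then holds C6 axial on ring A, ring B can close only with C9 equatorial and the C10 methyl axial and anti to O3, so C3 also fixes the quaternary C10 (sultone endo, tether outward on the diene as set in step 1). The step needs regioselectivity (C10 to C5, not to C6), which the tether length secures as a six- against a seven-membered ring. It also needs the cycloaddition to outrun a [1,5]-hydrogen shift from the inward C10 methyl, which the sulfonyl activation, the gem-dimethyl group and the twisted, s-cis-biased tetrasubstituted diene should allow. The cis-fused C5 configuration formed here is corrected in step 10.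

Step 8
Reactants: 14 tricyclic δ-sultone
Product: 17 (3R,5S,10S)-11-[tert-butyl(dimethyl)silyl]oxy-3α-hydroxy-5β-drim-8-en-6-one, via lithiated sultone 15 (not isolated), via lithium sulfite monoester 16 (not isolated)
Conditions: LiN(iPr)2, THF, −78 °C; then Me3SiOOSiMe3, −78 → 0 °C; aq NaHCO3
Reagents that add atoms: bis(trimethylsilyl) peroxide, C[Si](C)(C)OO[Si](C)(C)C
Why: Oxidative desulfonylation of the α-sulfonyl carbanion: oxygen transfer from the silyl peroxide to C6 gives an α-oxido sulfonate that should collapse to the C6 ketone and an alkyl sulfite, hydrolysed on work-up to the free C3 alcohol; only C6 changes, becoming sp2.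

Step 9
Reactants: 17 (3R,5S,10S)-11-[tert-butyl(dimethyl)silyl]oxy-3α-hydroxy-5β-drim-8-en-6-one; 18 3-methylbutanoyl chloride
Product: 19 (3R,5S,10S)-11-[tert-butyl(dimethyl)silyl]oxy-6-oxo-5β-drim-8-en-3α-yl 3-methylbutanoate
Conditions: 18, Et3N, DMAP, CH2Cl2, 0 → 23 °C
Reagents that add atoms: none
Why: DMAP-catalysed acylation of the hindered secondary alcohol with retention at C3; it also removes the hydroxyl that could otherwise sit as a bridged hemiketal with the C6 ketone during the next step.

Step 10
Reactants: 19 (3R,5S,10S)-11-[tert-butyl(dimethyl)silyl]oxy-6-oxo-5β-drim-8-en-3α-yl 3-methylbutanoate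
Product: 20 (3R,5R,9R,10R)-11-[tert-butyl(dimethyl)silyl]oxy-6-oxodrim-7-en-3α-yl 3-methylbutanoate (trans-fused, 5α-H, 9β-H)
Conditions: DBU (0.5 equiv), PhMe, 80 °C, to constant composition
Reagents that add atoms: none
Why: Base-mediated equilibration through the C6 enolate and dienolate (alkene conjugation plus epimerisation) should move C8=C9 into conjugation, turn C5 to the trans ring fusion, and settle C9 with CH2OTBS pseudoaxial and anti to the C10 methyl, where it avoids A(1,2) strain with the C8 methyl, as 9-formyl drim-7-enes do.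

Step 11
Reactants: 20 (3R,5R,9R,10R)-11-[tert-butyl(dimethyl)silyl]oxy-6-oxodrim-7-en-3α-yl 3-methylbutanoate
Product: 21 (3R,5R,9R,10R)-11-hydroxy-6-oxodrim-7-en-3α-yl 3-methylbutanoate
Conditions: HF·pyridine, THF, 0 → 23 °C
Reagents that add atoms: none
Why: Acidic fluoride desilylation frees the primary alcohol without forming a dienolate, so the ester, the enone and the C9 configuration should be kept.

Step 12
Reactants: 21 (3R,5R,9R,10R)-11-hydroxy-6-oxodrim-7-en-3α-yl 3-methylbutanoate; 22 isofraxidin (7-hydroxy-6,8-dimethoxycoumarin)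
Product: 23 target, (3R,5R,9R,10R)-11-[(6,8-dimethoxy-2-oxo-2H-chromen-7-yl)oxy]-6-oxodrim-7-en-3α-yl 3-methylbutanoate
Conditions: PPh3, DIAD, THF, 0 → 23 °C
Reagents that add atoms: none
Why: Mitsunobu etherification of the primary alcohol with an acidic phenol (both ortho positions blocked); no stereocenter is involved and the conditions are close to neutral.

**Compound list**

1 | but-2-yn-1-ol | CC#CCO | starting material
2 | prop-1-en-2-ylmagnesium bromide | C=C(C)[Mg]Br | starting material
3 | allyl bromide | C=CCBr | starting material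
4 | 3-methyl-4-(prop-1-en-2-yl)-2,5-dihydro-1,2-oxamagnesole (alkenylmagnesium alkoxide chelate) | CC1=C(C(C)=C)CO[Mg]1 | intermediate
5 | (2Z)-3-methyl-2-(prop-1-en-2-yl)hexa-2,5-dien-1-ol | OC/C(=C(/C)CC=C)C(C)=C | intermediate
6 | tert-butyl(dimethyl){[(2Z)-3-methyl-2-(prop-1-en-2-yl)hexa-2,5-dien-1-yl]oxy}silane | CC(C)(C)[Si](C)(C)OC/C(=C(/C)CC=C)C(C)=C | intermediate
7 | {(4Z)-5-{[tert-butyl(dimethyl)silyl]oxymethyl}-4,6-dimethylhepta-4,6-dien-1-yl}bis(3-methylbutan-2-yl)borane | CC(C)C(C)B(CCC/C(C)=C(\CO[Si](C)(C)C(C)(C)C)C(C)=C)C(C)C(C)C | intermediate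
8 | (4Z)-5-{[tert-butyl(dimethyl)silyl]oxymethyl}-4,6-dimethylhepta-4,6-dien-1-ol | CC(C)(C)[Si](C)(C)OC/C(=C(/C)CCCO)C(C)=C | intermediate
9 | 3-methylbuta-1,2-diene | CC(C)=C=C | starting material
10 | (4R,7Z)-8-{[tert-butyl(dimethyl)silyl]oxymethyl}-3,3,7,9-tetramethyldeca-1,7,9-trien-4-ol | C=CC(C)(C)[C@H](O)CC/C(C)=C(\CO[Si](C)(C)C(C)(C)C)C(C)=C | intermediate
11 | 2-chloroethanesulfonyl chloride | ClCCS(=O)(=O)Cl | starting material
12 | (4R,7Z)-8-{[tert-butyl(dimethyl)silyl]oxymethyl}-3,3,7,9-tetramethyldeca-1,7,9-trien-4-yl ethenesulfonate | C=CC(C)(C)[C@H](OS(=O)(=O)C=C)CC/C(C)=C(\CO[Si](C)(C)C(C)(C)C)C(C)=C | intermediate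
13 | (6R)-6-[(3Z)-4-{[tert-butyl(dimethyl)silyl]oxymethyl}-3,5-dimethylhexa-3,5-dien-1-yl]-5,5-dimethyl-5,6-dihydro-1,2-oxathiine 2,2-dioxide | O=S1(=O)C=CC(C)(C)[C@@H](CC/C(C)=C(\CO[Si](C)(C)C(C)(C)C)C(C)=C)O1 | intermediate
14 | (3R,5S,6S,10S)-11-[tert-butyl(dimethyl)silyl]oxy-5β-drim-8-ene with SO2 bridging the 3α-oxygen and C6 (tricyclic δ-sultone) | CC1=C(CO[Si](C)(C)C(C)(C)C)[C@@]2(C)CC[C@H]3OS(=O)(=O)[C@@H](C1)[C@@H]2C3(C)C | intermediate
15 | 6-lithio derivative of sultone 14 | CC1=C(CO[Si](C)(C)C(C)(C)C)[C@@]2(C)CC[C@H]3OS(=O)(=O)C([Li])(C1)[C@@H]2C3(C)C | intermediate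
16 | lithium sulfite monoester of 17 at O3 | CC1=C(CO[Si](C)(C)C(C)(C)C)[C@@]2(C)CC[C@@H](OS(=O)[O-])C(C)(C)[C@H]2C(=O)C1.[Li+] | intermediate
17 | (3R,5S,10S)-11-[tert-butyl(dimethyl)silyl]oxy-3α-hydroxy-5β-drim-8-en-6-one | CC1=C(CO[Si](C)(C)C(C)(C)C)[C@@]2(C)CC[C@@H](O)C(C)(C)[C@H]2C(=O)C1 | intermediate
18 | 3-methylbutanoyl chloride | CC(C)CC(=O)Cl | starting material
19 | (3R,5S,10S)-11-[tert-butyl(dimethyl)silyl]oxy-6-oxo-5β-drim-8-en-3α-yl 3-methylbutanoate | CC1=C(CO[Si](C)(C)C(C)(C)C)[C@@]2(C)CC[C@@H](OC(=O)CC(C)C)C(C)(C)[C@H]2C(=O)C1 | intermediate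
20 | (3R,5R,9R,10R)-11-[tert-butyl(dimethyl)silyl]oxy-6-oxodrim-7-en-3α-yl 3-methylbutanoate | CC(C)(C)[Si](C)(C)OC[C@@H]1C(C)=CC(=O)[C@H]2C(C)(C)[C@H](OC(=O)CC(C)C)CC[C@]12C | intermediate
21 | (3R,5R,9R,10R)-11-hydroxy-6-oxodrim-7-en-3α-yl 3-methylbutanoate | OC[C@@H]1C(C)=CC(=O)[C@H]2C(C)(C)[C@H](OC(=O)CC(C)C)CC[C@]12C | intermediate
22 | isofraxidin (7-hydroxy-6,8-dimethoxy-2H-chromen-2-one) | COc1cc2ccc(=O)oc2c(OC)c1O | starting material
23 | (3R,5R,9R,10R)-11-[(6,8-dimethoxy-2-oxo-2H-chromen-7-yl)oxy]-6-oxodrim-7-en-3α-yl 3-methylbutanoate | COc1cc2ccc(=O)oc2c(OC)c1OC[C@@H]1C(C)=CC(=O)[C@H]2C(C)(C)[C@H](OC(=O)CC(C)C)CC[C@]12C | target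

**Step count and risks**

Total step count: 12. Longest linear sequence: 12 steps (from but-2-yn-1-ol; all other building blocks are purchased).

Steps most likely to fail:

1. Step 7. The closure between the neopentyl C5 and the fully substituted C10 may be slower than a thermal [1,5]-hydrogen shift from the inward C10 methyl of the diene, or the diene may orient with C10 over C6. The fallback sets out from 10 and comes back at 17; it keeps the doubly tethered design but uses a carbonyl-activated dienophile that a Lewis acid can drive below 0 °C. Alcohol 10 is esterified with acryloyl chloride (Et3N, CH2Cl2) to the acrylate F1. Ring-closing metathesis with the second-generation Grubbs catalyst gives the 5,5-dimethyl-5,6-dihydropyran-2-one F2. Me2AlCl (CH2Cl2, −40 → 0 °C) promotes the intramolecular Diels–Alder reaction to the bridged tricyclic δ-lactone F3 under the same geometric control. Enolisation and hydroxylation at C6 (KN(SiMe3)2, then 2-(phenylsulfonyl)-3-phenyloxaziridine, THF, −78 °C) gives the α-hydroxy lactone F4. LiAlH4 opens it to the triol F5, and NaIO4 cleaves the C6 glycol, removing the former acrylate carbonyl carbon and delivering 17.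

2. Step 10. The equilibration may stop at an unfavourable ratio at C9, or the C9 epimer with CH2OTBS pseudoequatorial may be favoured. The fallback sets out from 20 (as whatever C9 mixture is obtained) and comes back at 21; it moves the equilibration to the aldehyde oxidation level, where the pseudoaxial preference is known from the polygodial–isotadeonal pair. The mixture of 20 and its C9 epimer F6 is desilylated (HF·pyridine) to 21 and its C9 epimer F7. Dess–Martin oxidation gives the 11-aldehydes, the 9-epi aldehyde F8 and the aldehyde F9. With C9 now α to a formyl group as well as γ to the enone, a trace of DBU at 23 °C should equilibrate them toward F9. NaBH4 (EtOH/CH2Cl2, −78 °C) then reduces the aldehyde selectively over the enone and returns 21.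

3. Step 12. Activation of C11–OH next to the acidic γ-position of the enone may lead to 1,6-elimination, or the hindered primary carbinol may couple slowly. The fallback sets out from 21 and comes back at 23; it removes the vinylogous acidity during the etherification. Luche reduction (NaBH4, CeCl3·7H2O, MeOH, −78 °C; hydride from the α face) gives the 6β-allylic alcohol F10. The Mitsunobu reaction with 22 (PPh3, DIAD) then takes place only at the primary C11 hydroxyl, the axial 6β-hydroxyl being shielded by the C10 and C4 methyls, to give the ether F11. Dess–Martin oxidation of the allylic alcohol restores the enone and gives 23.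

**Further compounds**

F1 | step 7 | (4R,7Z)-8-{[tert-butyl(dimethyl)silyl]oxymethyl}-3,3,7,9-tetramethyldeca-1,7,9-trien-4-yl prop-2-enoate | C=CC(C)(C)[C@H](OC(=O)C=C)CC/C(C)=C(\CO[Si](C)(C)C(C)(C)C)C(C)=C
F2 | step 7 | (6R)-6-[(3Z)-4-{[tert-butyl(dimethyl)silyl]oxymethyl}-3,5-dimethylhexa-3,5-dien-1-yl]-5,5-dimethyl-5,6-dihydro-2H-pyran-2-one | O=C1C=CC(C)(C)[C@@H](CC/C(C)=C(\CO[Si](C)(C)C(C)(C)C)C(C)=C)O1
F3 | step 7 | tricyclic δ-lactone, (3R,5S,6S,10S)-11-[tert-butyl(dimethyl)silyl]oxy-5β-drim-8-ene with C(=O) bridging the 3α-oxygen and C6 | CC1=C(CO[Si](C)(C)C(C)(C)C)[C@@]2(C)CC[C@H]3OC(=O)[C@@H](C1)[C@@H]2C3(C)C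
F4 | step 7 | 6-hydroxy derivative of lactone F3 (hydroxyl on the β face of C6) | CC1=C(CO[Si](C)(C)C(C)(C)C)[C@@]2(C)CC[C@H]3OC(=O)[C@@](O)(C1)[C@@H]2C3(C)C
F5 | step 7 | (3R,5S,10S)-11-[tert-butyl(dimethyl)silyl]oxy-6-(hydroxymethyl)-5β-drim-8-ene-3α,6-diol | CC1=C(CO[Si](C)(C)C(C)(C)C)[C@@]2(C)CC[C@@H](O)C(C)(C)[C@H]2[C@@](O)(CO)C1
F6 | step 10 | C9 epimer of 20 (9α-H, CH2OTBS β) | CC(C)(C)[Si](C)(C)OC[C@H]1C(C)=CC(=O)[C@H]2C(C)(C)[C@H](OC(=O)CC(C)C)CC[C@]12C
F7 | step 10 | C9 epimer of 21 | OC[C@H]1C(C)=CC(=O)[C@H]2C(C)(C)[C@H](OC(=O)CC(C)C)CC[C@]12C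
F8 | step 10 | 9-epi 11-aldehyde, 9β-formyl-6-oxodrim-7-en-3α-yl 3-methylbutanoate | O=C[C@H]1C(C)=CC(=O)[C@H]2C(C)(C)[C@H](OC(=O)CC(C)C)CC[C@]12C
F9 | step 10 | 11-aldehyde, 9α-formyl-6-oxodrim-7-en-3α-yl 3-methylbutanoate (9β-H) | O=C[C@@H]1C(C)=CC(=O)[C@H]2C(C)(C)[C@H](OC(=O)CC(C)C)CC[C@]12C
F10 | step 12 | 6β,11-dihydroxydrim-7-en-3α-yl 3-methylbutanoate | OC[C@@H]1C(C)=C[C@@H](O)[C@H]2C(C)(C)[C@H](OC(=O)CC(C)C)CC[C@]12C
F11 | step 12 | 11-[(6,8-dimethoxy-2-oxo-2H-chromen-7-yl)oxy]-6β-hydroxydrim-7-en-3α-yl 3-methylbutanoate | COc1cc2ccc(=O)oc2c(OC)c1OC[C@@H]1C(C)=C[C@@H](O)[C@H]2C(C)(C)[C@H](OC(=O)CC(C)C)CC[C@]12C
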